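The runs are calculated from invented constants, noise included.

Partner minus substrate is invariant in the overall equation, one of each going per product, and blue and green were charged with the same difference, 0.0300 M. So blue, with half of its charge turned, holds green's charge plus 0.0750 M of product, and comparing rates at one substrate level shows what that product does.

| flask | substrate | partner | free catalyst | time |
|---|---|---|---|---|
| blue | 0.150 M | 0.180 M | 0.00300 M |  |
| green | 0.0750 M | 0.105 M | 0.00300 M |  |
| violet | 0.0750 M | 0.180 M | 0.00300 M |  |
| ochre | 0.150 M | 0.360 M | 0.00300 M |  |
| grey | 0.150 M | 0.180 M | 9.90 × 10⁻⁴ M | 130 min |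

| run | time / min | [product] / M |
|---|---|---|
| blue run | 5.2 | 0.0050 |
| blue run | 9.9 | 0.0113 |
| blue run | 19 | 0.0215 |
| blue run | 36 | 0.0406 |
| blue run | 68 | 0.0734 |
| blue run | 130 | 0.1142 |
| green run | 5.2 | 0.0018 |
| green run | 9.9 | 0.0049 |
| green run | 19 | 0.0104 |
| green run | 36 | 0.0200 |
| green run | 68 | 0.0346 |
| green run | 130 | 0.0544 |
| violet run | 5.2 | 0.0028 |
| violet run | 9.9 | 0.0066 |
| violet run | 19 | 0.0143 |
| violet run | 36 | 0.0264 |
| violet run | 68 | 0.0444 |
| violet run | 130 | 0.0643 |
| ochre run | 5.2 | 0.0077 |
| ochre run | 9.9 | 0.0166 |
| ochre run | 19 | 0.0329 |
| ochre run | 36 | 0.0643 |
| ochre run | 68 | 0.1097 |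
| ochre run | 130 | 0.1429 |

(standard deviation of a reading: 4 × 10⁻⁴ M)

- reaction order in [partner] at the outset, round the charge of the blue run, defined at two percent of the substrate turned into product
- reaction order in [substrate] at the outset, round the charge of the blue run, defined at two percent of the substrate turned into product (one fixed amount of product, the same in the runs compared)
- the green run starts with 0.0750 M less of substrate and of partner than the blue run, and with no product. Compared where both hold the same amount of substrate, once fifteen percent of what the green run was charged with has turned into product, is the green run faster, slower or alike (within a tenth)?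
- product in the grey run at 130 min, as a share of the substrate charged

- Overall: substrate + partner -> product, with free catalyst as catalyst.
- Constant volume, constant temperature.
- An order is taken over about fifteen percent of the charge, up and down.

Blue averaged 0.783 mM min⁻¹ between 36 min and 130 min, a window that passes through green's early state, while green averaged 0.579 mM min⁻¹ between 9.9 min and 36 min, so green ran slower than blue. I divided that gap by the extra product and by the substrate and partner green held at 19 min. This gave the reading 0.446 L² mol⁻² min⁻¹, my product lift: rate gained per unit of product, substrate and partner, or autocatalysis if that is what it is.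

Grey holds a third of blue's catalyst, so its 130 min count as 42.9 min of blue time, where blue's readings give 47.7 mM. I assumed the lift needs no free catalyst, an untested assumption, as blue and green both held 0.00300 M. Running it for the other 87.1 min at half that product added 12.2 % of the charge, so I expected 43.9 %.

The forecast gave 0.62, 0.6, slower and 33 %, lower than my figure: “If the reaction is first order in catalyst, 130 min corresponds to about 43 blue minutes”.

The flask gave 0.60, 0.45, slower and 43.4 %.

    free catalyst + substrate → loaded catalyst + by-product (6.120 L mol⁻¹ min⁻¹)
    loaded catalyst + partner → product + free catalyst (3.684 L mol⁻¹ min⁻¹)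
    substrate + partner + product → 2 product (0.4206 L² mol⁻² min⁻¹)

The third equation carries no free catalyst. A fit with the main steps alone put grey at 32.6 %, 11 percentage points under the flask. With 43.4 % of grey's charge turned at 130 min, my reading of the lift gives 0.283 mM min⁻¹ at that moment in grey, against an average product formation of 0.501 mM min⁻¹ over grey's whole run.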